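With isochromene numbering, the carbocycle C4a–C5–C6–C7–C8–C8a holds an acyloin: the tertiary carbinol C7 beside ketone C8, flanked by ketone C6. The route rests on disconnecting C7–C8. A chiral triazolylidene catalyses an intramolecular crossed benzoin reaction in which a C8 aldehyde adds to the C7 carbonyl of a 1,2-diketone side chain, closing this ring on a preformed pyran and setting the C7 stereocentre in one operation. The precursor is a 3-formyl-4-(2,3-dioxobutylidene)-4H-pyran carrying the propenyl group, made from kojic acid by triflation, olefination, thionation, sulfide contraction and formylation. The protected O-methylorsellinic acid is esterified onto C7–OH afterwards.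

Key step: step 7

Assumption: the exocyclic C4a=C5 bond of 9 and 10 is a push–pull alkene that should equilibrate and is drawn in the Z form needed for ring closure, and the catalyst in step 7 is used as the enantiomer that delivers 7R (both hands are equally available).

Step 1
Reactants: 1 kojic acid (5-hydroxy-2-(hydroxymethyl)-4H-pyran-4-one)
Product: 2 6-(hydroxymethyl)-4-oxo-4H-pyran-3-yl trifluoromethanesulfonate
Conditions: PhNTf2, Et3N, CH2Cl2/DMF, 0 °C to rt
Reagents that add atoms: N-phenylbis(trifluoromethanesulfonimide), FC(F)(F)S(=O)(=O)N(c1ccccc1)S(=O)(=O)C(F)(F)F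
Why: The enolic 5-OH is far more acidic than the primary alcohol and should be sulfonylated selectively by PhNTf2 under mild base (O-triflation of an enol).

Step 2
Reactants: 2 6-(hydroxymethyl)-4-oxo-4H-pyran-3-yl trifluoromethanesulfonate
Product: 3 6-formyl-4-oxo-4H-pyran-3-yl trifluoromethanesulfonate
Conditions: Dess–Martin periodinane, CH2Cl2, rt
Reagents that add atoms: none
Why: Dess–Martin oxidation should take the primary alcohol to the aldehyde under neutral conditions that leave the enol triflate and the pyranone untouched.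

Step 3
Reactants: 3 6-formyl-4-oxo-4H-pyran-3-yl trifluoromethanesulfonate
Product: 4 4-oxo-6-[(1E)-prop-1-en-1-yl]-4H-pyran-3-yl trifluoromethanesulfonate
Conditions: CrCl2, CH3CHI2, THF, rt
Reagents that add atoms: 1,1-diiodoethane, CC(I)I
Why: In the Takai–Utimoto alkylidenation the geminal dichromium reagent from CH3CHI2 adds to the aldehyde and eliminates to the E-alkene, and divalent chromium alone should not insert into the enol triflate.

Step 4
Reactants: 4 4-oxo-6-[(1E)-prop-1-en-1-yl]-4H-pyran-3-yl trifluoromethanesulfonate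
Product: 5 6-[(1E)-prop-1-en-1-yl]-4-thioxo-4H-pyran-3-yl trifluoromethanesulfonate
Conditions: Lawesson reagent, toluene, 80 °C
Reagents that add atoms: Lawesson reagent, COc1ccc(cc1)P1(=S)SP(=S)(S1)c1ccc(OC)cc1
Why: Lawesson thionation exchanges the vinylogous ester carbonyl oxygen for sulfur, as is usual for 4-pyranones, while the sulfonate and the alkene are inert.

Step 5
Reactants: 5 6-[(1E)-prop-1-en-1-yl]-4-thioxo-4H-pyran-3-yl trifluoromethanesulfonate; 6 1-bromobutane-2,3-dione
Product: 9 (4Z)-4-(2,3-dioxobutylidene)-6-[(1E)-prop-1-en-1-yl]-4H-pyran-3-yl trifluoromethanesulfonate, via S-alkylpyrylium bromide 7 (not isolated), via spiro-thiirane 8 (not isolated)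
Conditions: 6, MeCN, rt; then PPh3, Et3N, 0 °C to rt
Reagents that add atoms: none
Why: In this Eschenmoser sulfide contraction, S-alkylation gives the 4-alkylthiopyrylium salt, deprotonation of its acidic SCH2CO group gives a thiocarbonyl ylide that closes to the thiirane, and PPh3 removes sulfur to leave the push–pull alkene.

Step 6
Reactants: 9 (4Z)-4-(2,3-dioxobutylidene)-6-[(1E)-prop-1-en-1-yl]-4H-pyran-3-yl trifluoromethanesulfonate
Product: 10 (4Z)-4-(2,3-dioxobutylidene)-6-[(1E)-prop-1-en-1-yl]-4H-pyran-3-carbaldehyde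
Conditions: Pd(OAc)2 (5 mol %), 1,3-bis(diphenylphosphino)propane, CO (1 atm), Et3SiH, Et3N, DMF, 70 °C
Reagents that add atoms: carbon monoxide, [C-]#[O+]
Why: Palladium-catalysed reductive carbonylation of the enol triflate (oxidative addition to zerovalent palladium, CO insertion, hydride transfer from Et3SiH) should give the aldehyde.

Step 7
Reactants: 10 (4Z)-4-(2,3-dioxobutylidene)-6-[(1E)-prop-1-en-1-yl]-4H-pyran-3-carbaldehyde
Product: 11 (7R)-7-hydroxy-7-methyl-3-[(1E)-prop-1-en-1-yl]-6H-isochromene-6,8(7H)-dione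
Conditions: cis-2-(pentafluorophenyl)-5a,10b-dihydro-4H,6H-indeno[2,1-b][1,2,4]triazolo[4,3-d][1,4]oxazin-2-ium tetrafluoroborate (15 mol %, the enantiomer that gives 11), iPr2NEt (15 mol %), toluene (0.02 M), rt
Reagents that add atoms: none
Why: The triazolylidene freed by iPr2NEt adds to the C8 aldehyde of 10 and proton transfer gives the Breslow intermediate, whose nucleophilic C8 attacks the C7 ketone before proton transfer and loss of the carbene release 11; this is the intramolecular crossed aldehyde–ketone benzoin reaction, known in enantioselective form for six-membered α-ketols with a tertiary carbinol. The carbocycle C4a–C5–C6–C7–C8–C8a closes by 6-exo-trig attack of C8 on the C7=O group. The C7 configuration is controlled by the catalyst: the aminoindanol backbone shields one face of the hydrogen-bonded enaminol, so only one face of the C7 ketone is approached. The step needs attack at C7 and not at C6 (a 5-exo alternative), which should follow because C6 is a deactivated doubly vinylogous ester carbonyl while C7 is an acetyl carbonyl activated by its neighbour. The homoenolate pathway is closed because the β-carbon C1 carries the ring oxygen, and the push–pull C4a=C5 bond can rotate into the reactive Z geometry.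

Step 8
Reactants: 12 methyl orsellinate (methyl 2,4-dihydroxy-6-methylbenzoate)
Product: 13 methyl 2-hydroxy-4-(methoxymethoxy)-6-methylbenzoate
Conditions: MOMCl (1.05 equiv), iPr2NEt, CH2Cl2, 0 °C
Reagents that add atoms: chloromethyl methyl ether, COCCl
Why: The 4-OH should be alkylated selectively because the 2-OH is hydrogen-bonded to the ester carbonyl (regioselective MOM ether formation).

Step 9
Reactants: 13 methyl 2-hydroxy-4-(methoxymethoxy)-6-methylbenzoate
Product: 14 methyl 2-methoxy-4-(methoxymethoxy)-6-methylbenzoate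
Conditions: MeI, K2CO3, DMF, 40 °C
Reagents that add atoms: iodomethane, CI
Why: Williamson O-methylation of the remaining chelated phenol proceeds under K2CO3 in DMF without affecting the MOM ether.

Step 10
Reactants: 14 methyl 2-methoxy-4-(methoxymethoxy)-6-methylbenzoate
Product: 15 2-methoxy-4-(methoxymethoxy)-6-methylbenzoic acid
Conditions: KOH, MeOH/H2O, 80 °C; then 1 M HCl to pH 4, 0 °C
Reagents that add atoms: potassium hydroxide, [K+].[OH-]
Why: Saponification of the hindered methyl ester needs forcing base, which the MOM ether tolerates, and cold mild acidification then frees the acid.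

Step 11
Reactants: 15 2-methoxy-4-(methoxymethoxy)-6-methylbenzoic acid; 11 (7R)-7-hydroxy-7-methyl-3-[(1E)-prop-1-en-1-yl]-6H-isochromene-6,8(7H)-dione
Product: 17 (7R)-7-methyl-6,8-dioxo-3-[(1E)-prop-1-en-1-yl]-7,8-dihydro-6H-isochromen-7-yl 2-methoxy-4-(methoxymethoxy)-6-methylbenzoate, via aroyl chloride 16 (not isolated)
Conditions: 15, 1-chloro-N,N,2-trimethylprop-1-en-1-amine, CH2Cl2, 0 °C to rt; then 11, DMAP, Et3N, CH2Cl2, rt to 40 °C
Reagents that add atoms: 1-chloro-N,N,2-trimethylprop-1-en-1-amine, CC(C)=C(Cl)N(C)C (supplies the chlorine of 16 only)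
Why: The chloroenamine forms the acid chloride without HCl, so the MOM ether survives, and DMAP-catalysed acylation by the electron-rich aroyl chloride should esterify the tertiary C7 alcohol without touching the stereocentre.

Step 12
Reactants: 17 (7R)-7-methyl-6,8-dioxo-3-[(1E)-prop-1-en-1-yl]-7,8-dihydro-6H-isochromen-7-yl 2-methoxy-4-(methoxymethoxy)-6-methylbenzoate
Product: 18 (7R)-7-methyl-6,8-dioxo-3-[(1E)-prop-1-en-1-yl]-7,8-dihydro-6H-isochromen-7-yl 4-hydroxy-2-methoxy-6-methylbenzoate (target)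
Conditions: TFA, CH2Cl2, H2O (2 equiv), 0 °C to rt
Reagents that add atoms: none
Why: Acidic hydrolysis of the MOM acetal frees the phenol, while the azaphilone core and the tertiary ester, whose alkyl carbon cannot ionise between two carbonyls, should be stable to acid.

Compound list
1 | kojic acid (5-hydroxy-2-(hydroxymethyl)-4H-pyran-4-one) | OCC1=CC(=O)C(O)=CO1 | starting material
2 | 6-(hydroxymethyl)-4-oxo-4H-pyran-3-yl trifluoromethanesulfonate | OCC1=CC(=O)C(OS(=O)(=O)C(F)(F)F)=CO1 | intermediate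
3 | 6-formyl-4-oxo-4H-pyran-3-yl trifluoromethanesulfonate | O=CC1=CC(=O)C(OS(=O)(=O)C(F)(F)F)=CO1 | intermediate
4 | 4-oxo-6-[(1E)-prop-1-en-1-yl]-4H-pyran-3-yl trifluoromethanesulfonate | C/C=C/C1=CC(=O)C(OS(=O)(=O)C(F)(F)F)=CO1 | intermediate
5 | 6-[(1E)-prop-1-en-1-yl]-4-thioxo-4H-pyran-3-yl trifluoromethanesulfonate | C/C=C/C1=CC(=S)C(OS(=O)(=O)C(F)(F)F)=CO1 | intermediate
6 | 1-bromobutane-2,3-dione | CC(=O)C(=O)CBr | starting material
7 | 4-[(2,3-dioxobutyl)sulfanyl]-2-[(1E)-prop-1-en-1-yl]-5-(trifluoromethanesulfonyloxy)pyrylium bromide | C/C=C/c1cc(SCC(=O)C(C)=O)c(OS(=O)(=O)C(F)(F)F)c[o+]1.[Br-] | intermediate (not isolated)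
8 | 3-(2-oxopropanoyl)-6'-[(1E)-prop-1-en-1-yl]spiro[thiirane-2,4'-pyran]-3'-yl trifluoromethanesulfonate (mixture of stereoisomers) | C/C=C/C1=CC2(SC2C(=O)C(C)=O)C(OS(=O)(=O)C(F)(F)F)=CO1 | intermediate (not isolated)
9 | (4Z)-4-(2,3-dioxobutylidene)-6-[(1E)-prop-1-en-1-yl]-4H-pyran-3-yl trifluoromethanesulfonate | C/C=C/C1=C/C(=C/C(=O)C(C)=O)C(OS(=O)(=O)C(F)(F)F)=CO1 | intermediate
10 | (4Z)-4-(2,3-dioxobutylidene)-6-[(1E)-prop-1-en-1-yl]-4H-pyran-3-carbaldehyde | C/C=C/C1=C/C(=C/C(=O)C(C)=O)C(C=O)=CO1 | intermediate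
11 | (7R)-7-hydroxy-7-methyl-3-[(1E)-prop-1-en-1-yl]-6H-isochromene-6,8(7H)-dione | C/C=C/C1=CC2=CC(=O)[C@@](C)(O)C(=O)C2=CO1 | intermediate
12 | methyl orsellinate (methyl 2,4-dihydroxy-6-methylbenzoate) | COC(=O)c1c(C)cc(O)cc1O | starting material
13 | methyl 2-hydroxy-4-(methoxymethoxy)-6-methylbenzoate | COC(=O)c1c(C)cc(OCOC)cc1O | intermediate
14 | methyl 2-methoxy-4-(methoxymethoxy)-6-methylbenzoate | COC(=O)c1c(C)cc(OCOC)cc1OC | intermediate
15 | 2-methoxy-4-(methoxymethoxy)-6-methylbenzoic acid | OC(=O)c1c(C)cc(OCOC)cc1OC | intermediate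
16 | 2-methoxy-4-(methoxymethoxy)-6-methylbenzoyl chloride | ClC(=O)c1c(C)cc(OCOC)cc1OC | intermediate (not isolated)
17 | (7R)-7-methyl-6,8-dioxo-3-[(1E)-prop-1-en-1-yl]-7,8-dihydro-6H-isochromen-7-yl 2-methoxy-4-(methoxymethoxy)-6-methylbenzoate | C/C=C/C1=CC2=CC(=O)[C@@](C)(OC(=O)c3c(C)cc(OCOC)cc3OC)C(=O)C2=CO1 | intermediate
18 | (7R)-7-methyl-6,8-dioxo-3-[(1E)-prop-1-en-1-yl]-7,8-dihydro-6H-isochromen-7-yl 4-hydroxy-2-methoxy-6-methylbenzoate | C/C=C/C1=CC2=CC(=O)[C@@](C)(OC(=O)c3c(C)cc(O)cc3OC)C(=O)C2=CO1 | target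

Total step count: 12. Longest linear sequence: 9 steps (steps 1 to 7, then 11 and 12); steps 8 to 10 form the three-step acid branch.

Steps most likely to fail

Step 7 (benzoin ring closure). The carbene may be sequestered by reversible addition to the electrophilic C1 position or to the diketone, so that turnover stops, or the ring may close with poor facial selectivity at C7. Fallback, setting out from 10: reductive ketyl–carbonyl coupling with SmI2 (divalent samarium; THF, t-BuOH, −78 °C) should close the same C7–C8 bond and give 7,8-dihydroxy-7-methyl-3-[(1E)-prop-1-en-1-yl]-7,8-dihydro-6H-isochromen-6-one F1 as a mixture of stereoisomers. Oxidation of its secondary allylic C8 alcohol with MnO2 in CH2Cl2 should give racemic 7-hydroxy-7-methyl-3-[(1E)-prop-1-en-1-yl]-6H-isochromene-6,8(7H)-dione F2. The enantiomers are separated by preparative chromatography on a chiral stationary phase, and the 7R enantiomer comes back to the route at 11.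

Step 5 (sulfide contraction with the free diketone). The unprotected 1,2-diketone may be attacked by PPh3 or Et3N during sulfur extrusion, and it may also be reduced by the silane in step 6. Fallback, setting out from 5: commercial 3,3-dimethoxybutan-2-one (CC(=O)C(C)(OC)OC) is brominated with phenyltrimethylammonium tribromide in THF to 1-bromo-3,3-dimethoxybutan-2-one F3. S-Alkylation of 5 with it gives 4-[(3,3-dimethoxy-2-oxobutyl)sulfanyl]-2-[(1E)-prop-1-en-1-yl]-5-(trifluoromethanesulfonyloxy)pyrylium bromide F4. Et3N and PPh3 take this through 3-(2,2-dimethoxypropanoyl)-6'-[(1E)-prop-1-en-1-yl]spiro[thiirane-2,4'-pyran]-3'-yl trifluoromethanesulfonate F5 to (4Z)-4-(3,3-dimethoxy-2-oxobutylidene)-6-[(1E)-prop-1-en-1-yl]-4H-pyran-3-yl trifluoromethanesulfonate F6. Formylation under the conditions of step 6 gives (4Z)-4-(3,3-dimethoxy-2-oxobutylidene)-6-[(1E)-prop-1-en-1-yl]-4H-pyran-3-carbaldehyde F7, and hydrolysis of the ketal with aqueous TFA in CH2Cl2 comes back to the route at 10.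

Step 11 (esterification). Acylation may stall because the di-ortho-substituted aroyl chloride and the tertiary alcohol are both hindered, so that base-induced degradation of the azaphilone overtakes ester formation. Fallback, setting out from 11: the acyl group is delivered as an unhindered ketene. Commercial orsellinic acid (Cc1cc(O)cc(O)c1C(=O)O) is condensed with acetone (trifluoroacetic anhydride, TFA) to 7-hydroxy-2,2,5-trimethyl-4H-1,3-benzodioxin-4-one F8, which is protected with MOMCl and iPr2NEt as 7-(methoxymethoxy)-2,2,5-trimethyl-4H-1,3-benzodioxin-4-one F9. Irradiation of F9 at 300 nm in CH2Cl2 in the presence of 11 should generate 4-(methoxymethoxy)-2-methyl-6-(oxomethylidene)cyclohexa-2,4-dien-1-one F10, which is trapped by the tertiary alcohol as (7R)-7-methyl-6,8-dioxo-3-[(1E)-prop-1-en-1-yl]-7,8-dihydro-6H-isochromen-7-yl 2-hydroxy-4-(methoxymethoxy)-6-methylbenzoate F11. Neutral O-methylation of the chelated phenol with MeI and Ag2O comes back to the route at 17.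

Further compounds
F1 | step 7 | 7,8-dihydroxy-7-methyl-3-[(1E)-prop-1-en-1-yl]-7,8-dihydro-6H-isochromen-6-one (mixture of stereoisomers) | C/C=C/C1=CC2=CC(=O)C(C)(O)C(O)C2=CO1
F2 | step 7 | racemic 7-hydroxy-7-methyl-3-[(1E)-prop-1-en-1-yl]-6H-isochromene-6,8(7H)-dione | C/C=C/C1=CC2=CC(=O)C(C)(O)C(=O)C2=CO1
F3 | step 5 | 1-bromo-3,3-dimethoxybutan-2-one | CC(OC)(OC)C(=O)CBr
F4 | step 5 | 4-[(3,3-dimethoxy-2-oxobutyl)sulfanyl]-2-[(1E)-prop-1-en-1-yl]-5-(trifluoromethanesulfonyloxy)pyrylium bromide | C/C=C/c1cc(SCC(=O)C(C)(OC)OC)c(OS(=O)(=O)C(F)(F)F)c[o+]1.[Br-]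
F5 | step 5 | 3-(2,2-dimethoxypropanoyl)-6'-[(1E)-prop-1-en-1-yl]spiro[thiirane-2,4'-pyran]-3'-yl trifluoromethanesulfonate (mixture of stereoisomers) | C/C=C/C1=CC2(SC2C(=O)C(C)(OC)OC)C(OS(=O)(=O)C(F)(F)F)=CO1
F6 | step 5 | (4Z)-4-(3,3-dimethoxy-2-oxobutylidene)-6-[(1E)-prop-1-en-1-yl]-4H-pyran-3-yl trifluoromethanesulfonate | C/C=C/C1=C/C(=C/C(=O)C(C)(OC)OC)C(OS(=O)(=O)C(F)(F)F)=CO1
F7 | step 5 | (4Z)-4-(3,3-dimethoxy-2-oxobutylidene)-6-[(1E)-prop-1-en-1-yl]-4H-pyran-3-carbaldehyde | C/C=C/C1=C/C(=C/C(=O)C(C)(OC)OC)C(C=O)=CO1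
F8 | step 11 | 7-hydroxy-2,2,5-trimethyl-4H-1,3-benzodioxin-4-one | CC1(C)OC(=O)c2c(C)cc(O)cc2O1
F9 | step 11 | 7-(methoxymethoxy)-2,2,5-trimethyl-4H-1,3-benzodioxin-4-one | CC1(C)OC(=O)c2c(C)cc(OCOC)cc2O1
F10 | step 11 | 4-(methoxymethoxy)-2-methyl-6-(oxomethylidene)cyclohexa-2,4-dien-1-one | O=C=C1C(C)=CC(OCOC)=CC1=O
F11 | step 11 | (7R)-7-methyl-6,8-dioxo-3-[(1E)-prop-1-en-1-yl]-7,8-dihydro-6H-isochromen-7-yl 2-hydroxy-4-(methoxymethoxy)-6-methylbenzoate | C/C=C/C1=CC2=CC(=O)[C@@](C)(OC(=O)c3c(C)cc(OCOC)cc3O)C(=O)C2=CO1
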